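All constants are invented; the run is a simulation.

Decide first what to watch: not the acid, but how hard the nucleophile draws electrophile out of solution against the dissolving that refills it.

- elm: solid electrophile 0.50 mM; nucleophile 0.650 mM; free base 1.50 mM (fed, over 2.5 s); scavenger 0.600 mM; time 1.0 min
- cedar: solid electrophile 0.50 mM; nucleophile 0.650 mM; free base 0.750 mM (fed, over 2.5 s); scavenger 0.600 mM; time 1.0 min
- part of the solid electrophile that has reacted (what has only dissolved counts as not reacted) at the end, elm
- part of the solid electrophile that has reacted (what has only dissolved counts as not reacted) at the end, cedar
- what raising the concentration of free base from its lowest to its highest value here does to the part of the solid electrophile that has reacted (what has only dissolved counts as not reacted) (changes below 5 percentage points count as none) (no change / it rises / it falls)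
- what is said of acid set free includes idle adduct
- solid electrophile is a solid; its amount is given per volume of the solution
- at the start none of the solid electrophile is in solution
- what has only dissolved of solid electrophile counts as not reacted
- run time (elm): 1.0 min
    electrophile + nucleophile → acid set free + product (k1 = 950 M⁻¹ s⁻¹)
    nucleophile + acid set free ⇌ protonated nucleophile, settled at all times (K2 = 54000 M⁻¹)
    acid set free + free base ⇌ salt of the base (K3 = 9400 M⁻¹, k3 = 34000 M⁻¹ s⁻¹)
    solid electrophile ⇌ electrophile, rate k4*(cs4 - [electrophile]) while solid is left; crystals form when [electrophile] > cs4 (cs4 = 0.073 mM, k4 = 0.51 s⁻¹)
    acid set free + free base ⇌ idle adduct, settled at all times (K5 = 2200 M⁻¹)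
    acid set free + scavenger → scavenged by-product (k6 = 6600 M⁻¹ s⁻¹)

Reckon the pull at the charge, 1.21: this ratio of the pseudo-first-order rate constant of step 1 to the dissolution coefficient has no time in it. While solid lasts and the two rates balance:

φ = 950 M⁻¹ s⁻¹ × [nucleophile] / 0.51 s⁻¹

[electrophile] = solubility / (1 + φ)

solid used per second = 0.51 s⁻¹ × solubility × φ / (1 + φ)

Now climb the ladder. By step 6 alone, the scavenger removes acid set free with a half-life of 0.18 s in cedar as charged, shorter than the 1.1 s of the electrophile by step 1 alone, and its charge exceeds that of the solid. I therefore count nucleophile bound by acid as free, which flatters φ. Dissolving alone closes the gap to solubility with a half-life of 1.36 s, shorter than the run, so I take the balance above to hold early. The tail is slower: with 0.150 mM of nucleophile remaining, dissolved electrophile halves every 4.86 s. Slowest is the solid: at the midway pull, 0.745, I estimate that it lasts about 31.5 s, inside the run. At its end, counting the nucleophile as already down to that remainder, φ = 0.279 gives 0.0571 mM dissolved, and the remaining time brings that down to 0.195% of the charge. My figure is 99.8% reacted, the same for elm and cedar, since free base stands nowhere in the reckoning.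

The forecast gives 99.5% for elm (97% to 100%), 99.5% for cedar (97% to 100%) and no change, holding that “the scavenger has enough capacity to keep releasing it”.

The simulation gives 99.7% for elm, 99.6% for cedar and no change, a difference of 0.027 percentage points. In cedar at 0.500 min, free nucleophile at 28.2% of its charge gives electrophile at 10.9% of the solid charged; the flask holds 10.7%. The neighbour flask is cedar with 0.16 mM of nucleophile, 0.320 equiv to the solid electrophile. At 1.00 min, its free nucleophile stands at 2.7% of that charge, so φ = 0.00813 and the balance puts electrophile at 14.5% of the solid charged. The flask holds 14.5%, with 31.1% reacted and 54.4% still solid.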